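**Retrosynthetic overview**

1. The strategy rests on the 2(5H)-furanone ring (O1, C2 carbonyl, C3 with the hydroxybutyl arm, C4–Br, C5 with exocyclic C6). It is a furan one oxidation level up whose α-carbons are C2 and C5, so bromine, side chain and C6 (as a methyl) can all sit on a tetrasubstituted furan before any lactone exists.
2. Target ⇐ its TBS ether ⇐ (Z)-iodomethylidene by ICl addition and HCl loss on the 5-methylidene lactone ⇐ dehydration of the C5 hemiketal.
3. Hemiketal ⇐ singlet-oxygen [4+2] on a 2-trimethylsilylfuran, with silicon marking C2 as the future carbonyl.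
4. Silylfuran ⇐ two α-metalations (methyl beside Br, then silicon at the last ring C–H) of the TBS-protected (R)-carbinol ⇐ CBS reduction ⇐ Weinreb acylation of 4-bromo-3-furyllithium from 3,4-dibromofuran.
5. Ring order: the furan ring is bought; the only ring formed is the transient bicyclic endoperoxide, after which the same five atoms re-close as the lactone.

Key step: step 6

Remark: hemiketal 18 is carried on as a mixture of C5 epimers because C5 becomes trigonal in step 7; N-methoxy-N-methylbutanamide is taken as a catalogue reagent.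

**Route**

Step 1
Reactants: 1 3,4-dibromofuran; 2 N-methoxy-N-methylbutanamide
Product: 5 1-(4-bromofuran-3-yl)butan-1-one, via 4-bromo-3-furyllithium 3 (not isolated), via lithium hemiaminal chelate 4 (not isolated)
Conditions: n-BuLi (1.0 equiv), Et2O, −78 °C; then 2, −78 → 0 °C; 1 M HCl
Reagents that add atoms: N-methoxy-N-methylbutanamide, CCCC(=O)N(C)OC
Why: Bromine–lithium exchange on one of the two equivalent bromides gives the β-furyllithium, which is held at −78 °C so that it does not isomerise, and its Weinreb ketone synthesis stops at the ketone because the chelated tetrahedral adduct survives until the acid quench.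

Step 2
Reactants: 5 1-(4-bromofuran-3-yl)butan-1-one
Product: 6 (1R)-1-(4-bromofuran-3-yl)butan-1-ol
Conditions: (S)-1-methyl-3,3-diphenyltetrahydro-1H,3H-pyrrolo[1,2-c][1,3,2]oxazaborole [(S)-Me-CBS, C18H20BNO] (10 mol %), BH3·SMe2, THF, −20 °C; MeOH, aqueous work-up
Reagents that add atoms: none
Why: Corey–Bakshi–Shibata reduction, in which the ketone binds the catalyst boron with the bromofuryl group as the large substituent and the n-propyl chain as the small one, so that hydride from the nitrogen-bound borane should reach the Si face and give the (R)-carbinol, as with aryl n-alkyl ketones.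

Step 3
Reactants: 6 (1R)-1-(4-bromofuran-3-yl)butan-1-ol; 7 tert-butyldimethylsilyl chloride
Product: 8 {[(1R)-1-(4-bromofuran-3-yl)butyl]oxy}(tert-butyl)dimethylsilane
Conditions: imidazole, DMF, rt
Reagents that add atoms: tert-butyldimethylsilyl chloride, CC(C)(C)[Si](C)(C)Cl
Why: Imidazole-promoted silylation of a secondary alcohol, which removes the acidic O–H before the two amide-base metalations and does not touch the stereocentre.

Step 4
Reactants: 8 {[(1R)-1-(4-bromofuran-3-yl)butyl]oxy}(tert-butyl)dimethylsilane; 9 iodomethane
Product: 11 {[(1R)-1-(4-bromo-5-methylfuran-3-yl)butyl]oxy}(tert-butyl)dimethylsilane, via bromine-flanked α-furyllithium 10 (not isolated)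
Conditions: lithium diisopropylamide (LDA, 1.1 equiv), THF, −78 °C; then 9, −78 → −20 °C
Reagents that add atoms: iodomethane, CI
Why: Directed deprotonation followed by SN2 alkylation, in which the α-hydrogen flanked by ring oxygen and bromine is by far the more acidic (as in the LDA lithiation of 3-bromofuran), the amide base avoids bromine–lithium exchange, and the other α-position is neither activated nor accessible next to the silyloxybutyl group.

Step 5
Reactants: 11 {[(1R)-1-(4-bromo-5-methylfuran-3-yl)butyl]oxy}(tert-butyl)dimethylsilane; 12 chlorotrimethylsilane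
Product: 14 {4-bromo-3-[(1R)-1-{[tert-butyl(dimethyl)silyl]oxy}butyl]-5-methylfuran-2-yl}(trimethyl)silane, via side-chain-flanked α-furyllithium 13 (not isolated)
Conditions: lithium 2,2,6,6-tetramethylpiperidide (LiTMP, 1.5 equiv), 12 present from the start (in situ quench), THF, −78 → −40 °C
Reagents that add atoms: chlorotrimethylsilane, C[Si](C)(C)Cl
Why: Deprotonative silylation with in situ trapping, in which the only ring hydrogen left is an α-furyl C–H that the stronger amide base removes without attacking the C–Br bond, while the chlorosilane already present captures the anion as it forms, pulling the equilibrium forward and outrunning both lateral metalation of the methyl group and a 1,4 O-to-C shift of the TBS group.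

Step 6
Reactants: 14 {4-bromo-3-[(1R)-1-{[tert-butyl(dimethyl)silyl]oxy}butyl]-5-methylfuran-2-yl}(trimethyl)silane; 15 dioxygen
Product: 18 4-bromo-3-[(1R)-1-{[tert-butyl(dimethyl)silyl]oxy}butyl]-5-hydroxy-5-methylfuran-2(5H)-one (C5 epimers), via endoperoxide 16 (not isolated), via keto silyl ester 17 (not isolated)
Conditions: O2, 5,10,15,20-tetraphenylporphyrin (C44H30N4, cat.), visible light, CH2Cl2, −78 °C; then H2O/THF, rt
Reagents that add atoms: dioxygen, O=O
Why: Sensitised singlet oxygen adds suprafacially across the furan diene termini C2 and C5 in a [4+2] cycloaddition to give the 2,3,7-trioxabicyclo[2.2.1]heptene 16, the only ring formed and a transient one. Silicon then shifts from C2 to the adjacent peroxide oxygen with O–O heterolysis and opening of the C5–O1 bond, so C2 becomes the carboxyl carbon of keto silyl ester 17; hydrolysis on work-up frees the acid, which re-closes on the C5 ketone by 5-exo-trig hemiketalisation. The closest known reaction is the regiospecific photooxygenation of 2-trialkylsilylfurans to 5-hydroxybutenolides. The selectivity needed is which α-carbon ends as the lactone carbonyl, and the trimethylsilyl group on the carbon next to the side chain fixes it. The new stereocentre C5 is uncontrolled and need not be controlled, since both epimers converge when C5 becomes trigonal in step 7, and C1' is not involved. The methyl, alkyl and silyl donors should keep the brominated furan electron-rich enough for the cycloaddition, and the neutral, metal-free conditions should leave the vinylic bromide and the silyl ether alone.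

Step 7
Reactants: 18 4-bromo-3-[(1R)-1-{[tert-butyl(dimethyl)silyl]oxy}butyl]-5-hydroxy-5-methylfuran-2(5H)-one
Product: 20 4-bromo-3-[(1R)-1-{[tert-butyl(dimethyl)silyl]oxy}butyl]-5-methylidenefuran-2(5H)-one, via C5 mesylate 19 (not isolated)
Conditions: MsCl, Et3N, CH2Cl2, 0 °C → rt
Reagents that add atoms: none
Why: Dehydration by sulfonylation and elimination, in which the hemiketal hydroxyl (or its ring-opened carboxylate, which leads to the same cation) is activated and methanesulfonate leaves from the acetal carbon with loss of a methyl hydrogen, the only β-hydrogens present, giving the exocyclic enol lactone under basic conditions that the silyl ether tolerates.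

Step 8
Reactants: 20 4-bromo-3-[(1R)-1-{[tert-butyl(dimethyl)silyl]oxy}butyl]-5-methylidenefuran-2(5H)-one; 21 iodine monochloride
Product: 23 (5Z)-4-bromo-3-[(1R)-1-{[tert-butyl(dimethyl)silyl]oxy}butyl]-5-(iodomethylidene)furan-2(5H)-one, via C5 iodochloride 22 (not isolated)
Conditions: 21 (1.1 equiv), CH2Cl2, −78 → 0 °C, dark; then Et3N, 0 °C → rt
Reagents that add atoms: iodine monochloride, ClI
Why: Halogen addition then dehydrohalogenation, as in the bromine addition and dehydrobromination of 5-methylidene-2(5H)-furanones: iodine adds to the terminal carbon and chloride to the oxygen-bearing C5 (Markovnikov), only the CH2I hydrogens are β to the chloride, and the (Z)-isomer should prevail because iodine on the O1 side avoids the C4 bromine.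

Step 9
Reactants: 23 (5Z)-4-bromo-3-[(1R)-1-{[tert-butyl(dimethyl)silyl]oxy}butyl]-5-(iodomethylidene)furan-2(5H)-one
Product: 24 (5Z)-4-bromo-3-[(1R)-1-hydroxybutyl]-5-(iodomethylidene)furan-2(5H)-one
Conditions: 48% aq HF, MeCN, 0 °C → rt
Reagents that add atoms: none
Why: Acidic fluoride cleavage of the silyl ether, driven by Si–F bond formation, under non-basic conditions that should spare the electrophilic halogenated alkylidene butenolide and leave the C1' configuration as set in step 2.

**Compound list**

1 | 3,4-dibromofuran | Brc1cocc1Br | starting material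
2 | N-methoxy-N-methylbutanamide | CCCC(=O)N(C)OC | starting material
3 | 4-bromo-3-furyllithium | [Li]c1cocc1Br | intermediate
4 | lithium 1-(4-bromofuran-3-yl)-1-[methoxy(methyl)amino]butan-1-olate (hemiaminal chelate) | CCCC(O[Li])(N(C)OC)c1cocc1Br | intermediate
5 | 1-(4-bromofuran-3-yl)butan-1-one | CCCC(=O)c1cocc1Br | intermediate
6 | (1R)-1-(4-bromofuran-3-yl)butan-1-ol | CCC[C@@H](O)c1cocc1Br | intermediate
7 | tert-butyldimethylsilyl chloride | CC(C)(C)[Si](C)(C)Cl | starting material
8 | {[(1R)-1-(4-bromofuran-3-yl)butyl]oxy}(tert-butyl)dimethylsilane | CCC[C@@H](O[Si](C)(C)C(C)(C)C)c1cocc1Br | intermediate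
9 | iodomethane | CI | starting material
10 | {3-bromo-4-[(1R)-1-{[tert-butyl(dimethyl)silyl]oxy}butyl]furan-2-yl}lithium | CCC[C@@H](O[Si](C)(C)C(C)(C)C)c1coc([Li])c1Br | intermediate
11 | {[(1R)-1-(4-bromo-5-methylfuran-3-yl)butyl]oxy}(tert-butyl)dimethylsilane | CCC[C@@H](O[Si](C)(C)C(C)(C)C)c1coc(C)c1Br | intermediate
12 | chlorotrimethylsilane | C[Si](C)(C)Cl | starting material
13 | {4-bromo-3-[(1R)-1-{[tert-butyl(dimethyl)silyl]oxy}butyl]-5-methylfuran-2-yl}lithium | CCC[C@@H](O[Si](C)(C)C(C)(C)C)c1c([Li])oc(C)c1Br | intermediate
14 | {4-bromo-3-[(1R)-1-{[tert-butyl(dimethyl)silyl]oxy}butyl]-5-methylfuran-2-yl}(trimethyl)silane | CCC[C@@H](O[Si](C)(C)C(C)(C)C)c1c(Br)c(C)oc1[Si](C)(C)C | intermediate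
15 | dioxygen | O=O | starting material
16 | 5-bromo-6-[(1R)-1-{[tert-butyl(dimethyl)silyl]oxy}butyl]-4-methyl-1-(trimethylsilyl)-2,3,7-trioxabicyclo[2.2.1]hept-5-ene (endoperoxide, bridgehead epimers) | CCC[C@@H](O[Si](C)(C)C(C)(C)C)C1=C(Br)C2(C)OOC1([Si](C)(C)C)O2 | intermediate
17 | trimethylsilyl (2E)-3-bromo-2-[(1R)-1-{[tert-butyl(dimethyl)silyl]oxy}butyl]-4-oxopent-2-enoate (carboxyl and acetyl cis) | CCC[C@@H](O[Si](C)(C)C(C)(C)C)/C(C(=O)O[Si](C)(C)C)=C(\Br)C(C)=O | intermediate
18 | 4-bromo-3-[(1R)-1-{[tert-butyl(dimethyl)silyl]oxy}butyl]-5-hydroxy-5-methylfuran-2(5H)-one (C5 epimers) | CCC[C@@H](O[Si](C)(C)C(C)(C)C)C1=C(Br)C(C)(O)OC1=O | intermediate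
19 | 3-bromo-4-[(1R)-1-{[tert-butyl(dimethyl)silyl]oxy}butyl]-2-methyl-5-oxo-2,5-dihydrofuran-2-yl methanesulfonate (C5 epimers) | CCC[C@@H](O[Si](C)(C)C(C)(C)C)C1=C(Br)C(C)(OS(C)(=O)=O)OC1=O | intermediate
20 | 4-bromo-3-[(1R)-1-{[tert-butyl(dimethyl)silyl]oxy}butyl]-5-methylidenefuran-2(5H)-one | CCC[C@@H](O[Si](C)(C)C(C)(C)C)C1=C(Br)C(=C)OC1=O | intermediate
21 | iodine monochloride | ClI | starting material
22 | 4-bromo-3-[(1R)-1-{[tert-butyl(dimethyl)silyl]oxy}butyl]-5-chloro-5-(iodomethyl)furan-2(5H)-one (C5 epimers) | CCC[C@@H](O[Si](C)(C)C(C)(C)C)C1=C(Br)C(Cl)(CI)OC1=O | intermediate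
23 | (5Z)-4-bromo-3-[(1R)-1-{[tert-butyl(dimethyl)silyl]oxy}butyl]-5-(iodomethylidene)furan-2(5H)-one | CCC[C@@H](O[Si](C)(C)C(C)(C)C)C1=C(Br)/C(=C/I)OC1=O | intermediate
24 | (5Z)-4-bromo-3-[(1R)-1-hydroxybutyl]-5-(iodomethylidene)furan-2(5H)-one | CCC[C@@H](O)C1=C(Br)/C(=C/I)OC1=O | target

**Step count and risks**

Total steps: 9. Longest linear sequence: 9 steps (1 → 24).

Steps most likely to fail:

Step 6 (key step). The bromine lowers the furan's reactivity, so the cycloaddition may be slow enough for the sensitiser to bleach, or the endoperoxide may fragment before silicon migrates. The fallback does not use singlet oxygen or silicon: it sets out from 11 and comes back at 18, bypassing steps 5 and 6. Furan 11 would be opened oxidatively with NBS and NaHCO3 in aqueous acetone at −20 °C, followed by pyridine, to give the cis keto-enal (2E)-3-bromo-2-[(1R)-1-{[tert-butyl(dimethyl)silyl]oxy}butyl]-4-oxopent-2-enal F2. Pinnick oxidation of the aldehyde (NaClO2, NaH2PO4, 2-methylbut-2-ene, t-BuOH/H2O) would then give the keto acid, which is the open tautomer of 18 and closes to it. Regiochemistry is then fixed by which α-carbon carries hydrogen, because that carbon becomes the carboxyl.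

Step 5. The hindered, only weakly acidified ring C–H may be deprotonated too slowly, or the base may be diverted into lateral metalation of the C5 methyl or a 1,4 O-to-C shift of the TBS group onto the lithiated carbon. The fallback replaces deprotonation by halogenation and exchange; it sets out from 11 and comes back at 14. NBS in DMF at 0 °C in the dark should brominate the sole free α-position to give {[(1R)-1-(2,4-dibromo-5-methylfuran-3-yl)butyl]oxy}(tert-butyl)dimethylsilane F1. One equivalent of n-BuLi in THF at −78 °C should then exchange the α-bromine selectively over the β-bromine to give the same lithio species 13, which chlorotrimethylsilane 12 converts into 14.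

Step 8. On base treatment the iodochloride may lose ICl again (halophilic attack on iodine) instead of HCl, or the addition to the electron-poor enol lactone may not go to completion. The fallback separates an irreversible capture from the elimination; it sets out from 20 and comes back at 23. N-iodosuccinimide in wet acetonitrile at 0 °C should add iodine and water across the exocyclic double bond to give the stable hemiketal 4-bromo-3-[(1R)-1-{[tert-butyl(dimethyl)silyl]oxy}butyl]-5-hydroxy-5-(iodomethyl)furan-2(5H)-one F3. This would be dehydrated as in step 7 (MsCl, Et3N, CH2Cl2) through 3-bromo-4-[(1R)-1-{[tert-butyl(dimethyl)silyl]oxy}butyl]-2-(iodomethyl)-5-oxo-2,5-dihydrofuran-2-yl methanesulfonate F4, which is not isolated, to give 23, with the (Z)-geometry again favoured by avoidance of the C4 bromine.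

**Further compounds**

F1 | step 5 | {[(1R)-1-(2,4-dibromo-5-methylfuran-3-yl)butyl]oxy}(tert-butyl)dimethylsilane | CCC[C@@H](O[Si](C)(C)C(C)(C)C)c1c(Br)oc(C)c1Br
F2 | step 6 | (2E)-3-bromo-2-[(1R)-1-{[tert-butyl(dimethyl)silyl]oxy}butyl]-4-oxopent-2-enal | CCC[C@@H](O[Si](C)(C)C(C)(C)C)/C(C=O)=C(\Br)C(C)=O
F3 | step 8 | 4-bromo-3-[(1R)-1-{[tert-butyl(dimethyl)silyl]oxy}butyl]-5-hydroxy-5-(iodomethyl)furan-2(5H)-one | CCC[C@@H](O[Si](C)(C)C(C)(C)C)C1=C(Br)C(O)(CI)OC1=O
F4 | step 8 | 3-bromo-4-[(1R)-1-{[tert-butyl(dimethyl)silyl]oxy}butyl]-2-(iodomethyl)-5-oxo-2,5-dihydrofuran-2-yl methanesulfonate | CCC[C@@H](O[Si](C)(C)C(C)(C)C)C1=C(Br)C(CI)(OS(C)(=O)=O)OC1=O
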